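**Strategy.** Ring C of the methoxyphenyl-bearing flavanone unit (O1''–C2''–C3''–C4''–C4a''–C8a'') is first built one atom too small, as a benzofuran-3(2H)-one whose silyl enol ether is cyclopropanated. In the key step, Fe(III) oxidation of this siloxy-cyclopropa[b]benzofuran cleaves the internal cyclopropane bond, because O1'' stabilises the C2'' radical and cation, and delivers the 8-iodochromone in one operation; the cyclopropane CH2 becomes C3''. Ligand-controlled conjugate addition of the anisyl group to C2''=C3'' then sets C2''. The iodide finally serves for an aryllead C-arylation of an enantioenriched flavanone β-keto ester (C3–C8'' bond, trans after decarboxylation).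

Key step: step 5

Assumption: a 2,3-diarylchroman-4-one with an α-hydrogen settles in the 2,3-trans (diequatorial) form under acid, so 2R fixes 3S; compound 1 is taken as a catalogue compound; the catalyst antipodes in steps 6 and 10 are those that give 2S and 2R, to be fixed on model substrates.

**Step 1**
Reactants: 1 1-[2,4-bis(benzyloxy)-6-hydroxyphenyl]ethan-1-one
Product: 2 1-[4,6-bis(benzyloxy)-2-hydroxy-3-iodophenyl]ethan-1-one
Conditions: I2, HIO3, EtOH–H2O, 40 °C
Reagents that add atoms: iodine, II; iodic acid, OI(=O)=O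
Why: Electrophilic aromatic iodination, expected ortho to the chelated phenol (C3) rather than between the two ethers as is usual for phloroacetophenone 4,6-diethers, which fixes the later C8'' attachment point next to the oxygen that becomes O1''.

**Step 2**
Reactants: 2 1-[4,6-bis(benzyloxy)-2-hydroxy-3-iodophenyl]ethan-1-one
Product: 4 4,6-bis(benzyloxy)-7-iodo-1-benzofuran-3(2H)-one, via bromoketone 3 (not isolated)
Conditions: CuBr2 (2.1 equiv), EtOAc–CHCl3, reflux; filter, evaporate; then NaOAc, EtOH, reflux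
Reagents that add atoms: none
Why: Copper(II) bromide α-bromination of the aryl methyl ketone (the bromine of 3 comes from CuBr2) followed by intramolecular Williamson O-alkylation (5-exo-tet) of the only free phenol should give the coumaranone, so the ring oxygen is unambiguously the one next to the iodinated carbon.

**Step 3**
Reactants: 4 4,6-bis(benzyloxy)-7-iodo-1-benzofuran-3(2H)-one
Product: 5 {[4,6-bis(benzyloxy)-7-iodo-1-benzofuran-3-yl]oxy}trimethylsilane
Conditions: TMSOTf, Et3N, CH2Cl2, 0 °C; used without chromatography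
Reagents that add atoms: trimethylsilyl trifluoromethanesulfonate, C[Si](C)(C)OS(=O)(=O)C(F)(F)F
Why: Soft enolisation and O-silylation of the readily enolised coumaranone should give the 3-siloxybenzofuran (silyl enol ether formation).

**Step 4**
Reactants: 5 {[4,6-bis(benzyloxy)-7-iodo-1-benzofuran-3-yl]oxy}trimethylsilane
Product: 6 {[4,6-bis(benzyloxy)-3-iodo-1,1a-dihydro-6bH-cyclopropa[b][1]benzofuran-6b-yl]oxy}trimethylsilane (racemic, cis-fused)
Conditions: Et2Zn, CH2I2, CH2Cl2, 0 °C to rt
Reagents that add atoms: diiodomethane, ICI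
Why: Furukawa-modified Simmons–Smith cyclopropanation of an electron-rich silyl enol ether; both new bonds form on one face, so the bicycle is cis-fused and racemic, which is irrelevant because both centres are destroyed in step 5.

**Step 5**
Reactants: 6 {[4,6-bis(benzyloxy)-3-iodo-1,1a-dihydro-6bH-cyclopropa[b][1]benzofuran-6b-yl]oxy}trimethylsilane
Product: 8 5,7-bis(benzyloxy)-8-iodo-4H-chromen-4-one, via 2-chlorochromanone 7 (not isolated)
Conditions: FeCl3 (2.5 equiv), DMF, 0 °C to rt; then NaOAc, MeOH, 40 °C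
Reagents that add atoms: none
Why: Fe(III) oxidises the siloxycyclopropane (silyl transfer to chloride and an iron alkoxide, or electron transfer) to a cyclopropyloxy radical, whose β-scission breaks the internal C1a–C6b bond so that the five-membered O-heterocycle opens into the six-membered ring with a radical at the future C2''; chlorine transfer from a second FeCl3 gives the α-chloro ether 7, which loses HCl through the O1''-stabilised oxocarbenium ion to give the C2''=C3'' enone. The closest known reaction type is the Ito–Saegusa oxidative one-carbon ring expansion of bicyclic trimethylsiloxycyclopropanes to cycloalkenones. No ring is closed by bond formation: the six-membered ring (O1'', C2'', C3'' = former cyclopropane CH2, C4'', C4a'', C8a'') arises by cleavage of the zero-atom bridge of the 2-oxabicyclo[3.1.0]hexane, and no stereocentre is created because C2'' ends sp2. The selectivity needed is cleavage of the internal rather than the exocyclic cyclopropane bond; the ring oxygen on C1a secures it, because the ring-expanded radical is an α-alkoxy radical whereas the alternative is a primary alkyl radical. Chemoselectivity over the aryl iodide and the benzyl ethers rests on the mild Fe(III)/DMF conditions, which should act only on the strained siloxycyclopropane.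

**Step 6**
Reactants: 8 5,7-bis(benzyloxy)-8-iodo-4H-chromen-4-one; 9 (4-methoxyphenyl)boronic acid
Product: 10 (2S)-5,7-bis(benzyloxy)-8-iodo-2-(4-methoxyphenyl)chroman-4-one
Conditions: Pd(OCOCF3)2 (5 mol%), t-BuPyOx (6 mol%, antipode that gives 2S), NH4PF6, H2O, ClCH2CH2Cl, 60 °C
Reagents that add atoms: none
Why: Pd(II)/pyridine-oxazoline-catalysed asymmetric conjugate addition of an arylboronic acid to a chromone; the ligand decides which face of C2''=C3'' the aryl–Pd species attacks and so sets C2'' as S, and the hindered electron-rich aryl iodide should stay untouched because the cycle remains at Pd(II).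

**Step 7**
Reactants: 10 (2S)-5,7-bis(benzyloxy)-8-iodo-2-(4-methoxyphenyl)chroman-4-one
Product: 11 (2S)-5,7-bis(benzyloxy)-2-(4-methoxyphenyl)-8-(trimethylstannyl)chroman-4-one
Conditions: Me3SnSnMe3, Pd(PPh3)4 (5 mol%), toluene, 100 °C
Reagents that add atoms: hexamethylditin, C[Sn](C)(C)[Sn](C)(C)C
Why: Pd(0)-catalysed stannylation of an aryl iodide with a distannane (Stille–Kelly type) under neutral conditions that should leave the flavanone stereocentre untouched.

**Step 8**
Reactants: 1 1-[2,4-bis(benzyloxy)-6-hydroxyphenyl]ethan-1-one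
Product: 12 tert-butyl 3-[2,4-bis(benzyloxy)-6-hydroxyphenyl]-3-oxopropanoate
Conditions: LiHMDS (3.3 equiv), THF, −78 °C; Boc2O, −78 to −20 °C; aq. NH4Cl
Reagents that add atoms: di-tert-butyl dicarbonate, CC(C)(C)OC(=O)OC(=O)OC(C)(C)C
Why: Claisen-type C-acylation of the ketone enolate within the phenoxide–enolate dianion; the tert-butyl ester suppresses lactonisation to a 4-hydroxycoumarin.

**Step 9**
Reactants: 12 tert-butyl 3-[2,4-bis(benzyloxy)-6-hydroxyphenyl]-3-oxopropanoate; 13 4-(benzyloxy)benzaldehyde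
Product: 14 tert-butyl 2-[2,4-bis(benzyloxy)-6-hydroxybenzoyl]-3-[4-(benzyloxy)phenyl]prop-2-enoate (E/Z mixture)
Conditions: piperidine (cat.), AcOH (cat.), 4 Å MS, toluene, rt
Reagents that add atoms: none
Why: Knoevenagel condensation of the β-keto ester with the aldehyde under piperidinium acetate catalysis; the alkene geometry is lost in the next step.

**Step 10**
Reactants: 14 tert-butyl 2-[2,4-bis(benzyloxy)-6-hydroxybenzoyl]-3-[4-(benzyloxy)phenyl]prop-2-enoate
Product: 15 tert-butyl (2R)-5,7-bis(benzyloxy)-2-[4-(benzyloxy)phenyl]-4-oxochromane-3-carboxylate (C3 epimers and enol)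
Conditions: cinchona-derived thiourea (10 mol%, pseudoenantiomer that gives 2R), toluene, −25 °C
Reagents that add atoms: none
Why: Bifunctional thiourea–tertiary amine catalysed intramolecular oxa-Michael addition (6-endo-trig) of the phenol to the alkylidene β-keto ester; the catalyst binds the dicarbonyl and delivers the phenoxide to one face, setting C2 as R.

**Step 11**
Reactants: 11 (2S)-5,7-bis(benzyloxy)-2-(4-methoxyphenyl)-8-(trimethylstannyl)chroman-4-one; 15 tert-butyl (2R)-5,7-bis(benzyloxy)-2-[4-(benzyloxy)phenyl]-4-oxochromane-3-carboxylate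
Product: 17 tert-butyl 5,7-bis(benzyloxy)-2-[4-(benzyloxy)phenyl]-3-[(2S)-5,7-bis(benzyloxy)-2-(4-methoxyphenyl)-4-oxochroman-8-yl]-4-oxochromane-3-carboxylate (C2 geometry as in 15, C3 not assigned), via aryllead triacetate 16 (not isolated)
Conditions: Pb(OAc)4, Hg(OAc)2 (5 mol%), CHCl3, 40 °C; then 15, pyridine, CHCl3, 40–60 °C
Reagents that add atoms: none
Why: Tin–lead exchange gives the aryllead triacetate, whose ligand coupling with the β-keto ester (Pinhey arylation) should form the quaternary C3–C8'' bond; the configuration of the new quaternary centre is erased in step 12.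

**Step 12**
Reactants: 17 tert-butyl 5,7-bis(benzyloxy)-2-[4-(benzyloxy)phenyl]-3-[(2S)-5,7-bis(benzyloxy)-2-(4-methoxyphenyl)-4-oxochroman-8-yl]-4-oxochromane-3-carboxylate
Product: 19 (2S)-5,7-bis(benzyloxy)-8-{(2R,3S)-5,7-bis(benzyloxy)-2-[4-(benzyloxy)phenyl]-4-oxochroman-3-yl}-2-(4-methoxyphenyl)chroman-4-one, via β-keto acid 18 (not isolated)
Conditions: TFA, CH2Cl2, 0 °C to rt; evaporate; toluene, 80 °C
Reagents that add atoms: none
Why: Acidolysis of the tert-butyl ester and thermal decarboxylation of the β-keto acid; protonation of the enol and acid-mediated equilibration at C3 should place the C3 aryl trans to the C2 aryl (both equatorial), so 2R gives 3S.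

**Step 13**
Reactants: 19 (2S)-5,7-bis(benzyloxy)-8-{(2R,3S)-5,7-bis(benzyloxy)-2-[4-(benzyloxy)phenyl]-4-oxochroman-3-yl}-2-(4-methoxyphenyl)chroman-4-one
Product: 20 (2S)-8-[(2R,3S)-5,7-dihydroxy-2-(4-hydroxyphenyl)-4-oxochroman-3-yl]-5,7-dihydroxy-2-(4-methoxyphenyl)chroman-4-one
Conditions: H2 (1 atm), 10% Pd/C, EtOAc–MeOH, rt
Reagents that add atoms: none
Why: Hydrogenolysis of the five aryl benzyl ethers under neutral conditions; the methyl ether, both ketones and the three stereocentres should survive if the reaction is stopped once the ethers are consumed.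

**Compound list**
1 | 1-[2,4-bis(benzyloxy)-6-hydroxyphenyl]ethan-1-one | CC(=O)c1c(O)cc(OCc2ccccc2)cc1OCc1ccccc1 | starting material
2 | 1-[4,6-bis(benzyloxy)-2-hydroxy-3-iodophenyl]ethan-1-one | CC(=O)c1c(O)c(I)c(OCc2ccccc2)cc1OCc1ccccc1 | intermediate
3 | 1-[4,6-bis(benzyloxy)-2-hydroxy-3-iodophenyl]-2-bromoethan-1-one | O=C(CBr)c1c(O)c(I)c(OCc2ccccc2)cc1OCc1ccccc1 | intermediate
4 | 4,6-bis(benzyloxy)-7-iodo-1-benzofuran-3(2H)-one | O=C1COc2c(I)c(OCc3ccccc3)cc(OCc3ccccc3)c12 | intermediate
5 | {[4,6-bis(benzyloxy)-7-iodo-1-benzofuran-3-yl]oxy}trimethylsilane | C[Si](C)(C)Oc1coc2c(I)c(OCc3ccccc3)cc(OCc3ccccc3)c12 | intermediate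
6 | {[4,6-bis(benzyloxy)-3-iodo-1,1a-dihydro-6bH-cyclopropa[b][1]benzofuran-6b-yl]oxy}trimethylsilane (racemic, cis-fused) | C[Si](C)(C)OC12CC1Oc1c(I)c(OCc3ccccc3)cc(OCc3ccccc3)c12 | intermediate
7 | 5,7-bis(benzyloxy)-2-chloro-8-iodochroman-4-one (racemic) | O=C1CC(Cl)Oc2c(I)c(OCc3ccccc3)cc(OCc3ccccc3)c12 | intermediate
8 | 5,7-bis(benzyloxy)-8-iodo-4H-chromen-4-one | O=c1ccoc2c(I)c(OCc3ccccc3)cc(OCc3ccccc3)c12 | intermediate
9 | (4-methoxyphenyl)boronic acid | COc1ccc(B(O)O)cc1 | starting material
10 | (2S)-5,7-bis(benzyloxy)-8-iodo-2-(4-methoxyphenyl)chroman-4-one | COc1ccc([C@@H]2CC(=O)c3c(OCc4ccccc4)cc(OCc4ccccc4)c(I)c3O2)cc1 | intermediate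
11 | (2S)-5,7-bis(benzyloxy)-2-(4-methoxyphenyl)-8-(trimethylstannyl)chroman-4-one | COc1ccc([C@@H]2CC(=O)c3c(OCc4ccccc4)cc(OCc4ccccc4)c([Sn](C)(C)C)c3O2)cc1 | intermediate
12 | tert-butyl 3-[2,4-bis(benzyloxy)-6-hydroxyphenyl]-3-oxopropanoate | CC(C)(C)OC(=O)CC(=O)c1c(O)cc(OCc2ccccc2)cc1OCc1ccccc1 | intermediate
13 | 4-(benzyloxy)benzaldehyde | O=Cc1ccc(OCc2ccccc2)cc1 | starting material
14 | tert-butyl 2-[2,4-bis(benzyloxy)-6-hydroxybenzoyl]-3-[4-(benzyloxy)phenyl]prop-2-enoate (E/Z mixture) | CC(C)(C)OC(=O)C(=Cc1ccc(OCc2ccccc2)cc1)C(=O)c1c(O)cc(OCc2ccccc2)cc1OCc1ccccc1 | intermediate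
15 | tert-butyl (2R)-5,7-bis(benzyloxy)-2-[4-(benzyloxy)phenyl]-4-oxochromane-3-carboxylate (C3 epimers) | CC(C)(C)OC(=O)C1C(=O)c2c(OCc3ccccc3)cc(OCc3ccccc3)cc2O[C@H]1c1ccc(OCc2ccccc2)cc1 | intermediate
16 | [(2S)-5,7-bis(benzyloxy)-2-(4-methoxyphenyl)-4-oxochroman-8-yl]lead triacetate | COc1ccc([C@@H]2CC(=O)c3c(OCc4ccccc4)cc(OCc4ccccc4)c([Pb](OC(C)=O)(OC(C)=O)OC(C)=O)c3O2)cc1 | intermediate
17 | tert-butyl 5,7-bis(benzyloxy)-2-[4-(benzyloxy)phenyl]-3-[(2S)-5,7-bis(benzyloxy)-2-(4-methoxyphenyl)-4-oxochroman-8-yl]-4-oxochromane-3-carboxylate (C2 geometry of 15, formally 2S because C3 is now quaternary; C3 not assigned) | COc1ccc([C@@H]2CC(=O)c3c(OCc4ccccc4)cc(OCc4ccccc4)c(C4(C(=O)OC(C)(C)C)C(=O)c5c(OCc6ccccc6)cc(OCc6ccccc6)cc5O[C@H]4c4ccc(OCc5ccccc5)cc4)c3O2)cc1 | intermediate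
18 | the corresponding 3-carboxylic acid of 17 | COc1ccc([C@@H]2CC(=O)c3c(OCc4ccccc4)cc(OCc4ccccc4)c(C4(C(=O)O)C(=O)c5c(OCc6ccccc6)cc(OCc6ccccc6)cc5O[C@H]4c4ccc(OCc5ccccc5)cc4)c3O2)cc1 | intermediate
19 | (2S)-5,7-bis(benzyloxy)-8-{(2R,3S)-5,7-bis(benzyloxy)-2-[4-(benzyloxy)phenyl]-4-oxochroman-3-yl}-2-(4-methoxyphenyl)chroman-4-one | COc1ccc([C@@H]2CC(=O)c3c(OCc4ccccc4)cc(OCc4ccccc4)c([C@@H]4C(=O)c5c(OCc6ccccc6)cc(OCc6ccccc6)cc5O[C@H]4c4ccc(OCc5ccccc5)cc4)c3O2)cc1 | intermediate
20 | (2S)-8-[(2R,3S)-5,7-dihydroxy-2-(4-hydroxyphenyl)-4-oxochroman-3-yl]-5,7-dihydroxy-2-(4-methoxyphenyl)chroman-4-one | COc1ccc([C@@H]2CC(=O)c3c(O)cc(O)c([C@@H]4C(=O)c5c(O)cc(O)cc5O[C@H]4c4ccc(O)cc4)c3O2)cc1 | target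

**Totals.** Total step count: 13. Longest linear sequence: 10 steps (1–7, then 11–13).

**Steps most likely to fail**

1. Step 4. Carbenoid transfer to the C2=C3 bond may be too slow because that bond is part of a benzofuran, or zinc iodide may strip the silyl group first and return the coumaranone. The fallback is a different one-carbon ring expansion that sets out from 4. A Mannich reaction with Eschenmoser's salt should give the Mannich base F1 (as its hydroiodide). Warming eliminates dimethylamine to give the 2-methylidene coumaranone F2. Catalytic tributylphosphine should then isomerise F2 by conjugate addition, proton shift to the ylide, β-elimination of the aryloxide, 6-endo oxa-Michael re-closure and loss of the phosphine; this is the mechanistic counterpart of the nucleophile-mediated aurone-to-flavone ring expansion. The fallback returns to the route at 8.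

2. Step 11. Tin–lead exchange may stall at the di-ortho-substituted stannane, or ligand coupling at the crowded C3 may be slower than base-induced retro-oxa-Michael opening of 15, which would erode the C2 configuration. The fallback sets out from 10. Oxidation of the aryl iodide (mCPBA, TsOH) and capture with 1,3,5-trimethoxybenzene should give the aryl(2,4,6-trimethoxyphenyl)iodonium tosylate F3. Its reaction with the pre-formed sodium enolate of 15 (NaH, DMF, 0 °C) is a metal-free α-arylation of a β-keto ester by a diaryliodonium salt, the trimethoxyphenyl group staying on iodine. It returns to the route at 17.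

3. Step 6. Traces of Pd(0) may insert into the C–I bond (biaryl formation, catalyst loss), or the facial selectivity may be insufficient. The fallback postpones the conjugate addition until no halide is present and sets out from 8. Stannylation gives the chromone stannane F4 and tin–lead exchange the aryllead triacetate F5. Pinhey arylation of 15 gives the coupled β-keto ester F6. TFA and heat, by way of the β-keto acid F7, give the flavanone–chromone F8. The same Pd/pyridine-oxazoline addition of 9, or a Rh/chiral diene variant, to the halogen-free chromone F8 then sets C2''. It returns to the route at 19.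

**Further compounds**
F1 | step 4 | 4,6-bis(benzyloxy)-2-[(dimethylamino)methyl]-7-iodo-1-benzofuran-3(2H)-one | CN(C)CC1Oc2c(I)c(OCc3ccccc3)cc(OCc3ccccc3)c2C1=O
F2 | step 4 | 4,6-bis(benzyloxy)-7-iodo-2-methylidene-1-benzofuran-3(2H)-one | C=C1Oc2c(I)c(OCc3ccccc3)cc(OCc3ccccc3)c2C1=O
F3 | step 11 | [(2S)-5,7-bis(benzyloxy)-2-(4-methoxyphenyl)-4-oxochroman-8-yl](2,4,6-trimethoxyphenyl)iodonium 4-methylbenzenesulfonate | COc1ccc([C@@H]2CC(=O)c3c(OCc4ccccc4)cc(OCc4ccccc4)c([I+]c4c(OC)cc(OC)cc4OC)c3O2)cc1.Cc1ccc(S(=O)(=O)[O-])cc1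
F4 | step 6 | 5,7-bis(benzyloxy)-8-(trimethylstannyl)-4H-chromen-4-one | C[Sn](C)(C)c1c(OCc2ccccc2)cc(OCc2ccccc2)c2c(=O)ccoc12
F5 | step 6 | [5,7-bis(benzyloxy)-4-oxo-4H-chromen-8-yl]lead triacetate | CC(=O)O[Pb](OC(C)=O)(OC(C)=O)c1c(OCc2ccccc2)cc(OCc2ccccc2)c2c(=O)ccoc12
F6 | step 6 | tert-butyl 5,7-bis(benzyloxy)-2-[4-(benzyloxy)phenyl]-3-[5,7-bis(benzyloxy)-4-oxo-4H-chromen-8-yl]-4-oxochromane-3-carboxylate (C2 geometry of 15, C3 not assigned) | CC(C)(C)OC(=O)C1(c2c(OCc3ccccc3)cc(OCc3ccccc3)c3c(=O)ccoc23)C(=O)c2c(OCc3ccccc3)cc(OCc3ccccc3)cc2O[C@H]1c1ccc(OCc2ccccc2)cc1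
F7 | step 6 | the corresponding 3-carboxylic acid of F6 | OC(=O)C1(c2c(OCc3ccccc3)cc(OCc3ccccc3)c3c(=O)ccoc23)C(=O)c2c(OCc3ccccc3)cc(OCc3ccccc3)cc2O[C@H]1c1ccc(OCc2ccccc2)cc1
F8 | step 6 | 5,7-bis(benzyloxy)-8-{(2R,3S)-5,7-bis(benzyloxy)-2-[4-(benzyloxy)phenyl]-4-oxochroman-3-yl}-4H-chromen-4-one | O=c1ccoc2c([C@@H]3C(=O)c4c(OCc5ccccc5)cc(OCc5ccccc5)cc4O[C@H]3c3ccc(OCc4ccccc4)cc3)c(OCc3ccccc3)cc(OCc3ccccc3)c12
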